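**Strategy.** The route rests on cutting the bond between the benzylic carbon and bornane C6, which turns the benzylic CH2 into an aryl aldehyde and C6 into one end of a C5=C6 alkene. The C2 ether oxygen and the C6 benzylic carbon both point endo and flank the methyl-bearing bridgehead C1. A formyl group ortho to the oxygen of a 2-endo-aryloxyborn-5-ene is therefore held against the endo face of C6. Rhodium-catalysed hydroacylation then makes the C–C bond, closes the seven-membered oxepane ring and fixes the C6 stereocentre in one operation. The precursor is 2-(born-5-en-2-endo-yloxy)-4,6-bis(methoxymethoxy)benzaldehyde, joined by SNAr from (+)-borneol-derived bornenol and a fluoro aldehyde.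

Key step: step 8

Remark on numbering: bornane numbering is used for the terpene part (C1 methyl-bearing bridgehead, C2 oxygen-bearing carbon, C4 second bridgehead, C7 the CMe2 bridge).

Assumption: N-methoxy-N,3-dimethylbutanamide (20) is taken as a purchasable amide; if it had to be made, isovaleryl chloride and N,O-dimethylhydroxylamine hydrochloride would give it in one operation.

Step 1
Reactants: 1 (1R,2S,4R)-(+)-borneol; 2 acetic anhydride
Product: 3 (1R,2S,4R)-bornyl acetate
Conditions: Ac2O, pyridine, DMAP (cat.), CH2Cl2, 0 °C → rt
Reagents that add atoms: acetic anhydride, CC(=O)OC(C)=O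
Why: DMAP-catalysed O-acylation (esterification) of the endo secondary alcohol touches no stereocentre, and the acetate shields the carbinol and deactivates the neighbouring C3 methylene towards the oxidant of step 2.

Step 2
Reactants: 3 (1R,2S,4R)-bornyl acetate
Product: 4 (1R,2S,4R)-5-oxobornan-2-endo-yl acetate
Conditions: CrO3, AcOH–Ac2O, rt
Reagents that add atoms: chromium trioxide CrO3, O=[Cr](=O)=O
Why: Chromic acid oxidation of an unactivated methylene (remote C–H oxidation) is established on bornyl acetate to favour C5, the CH2 farthest from the electron-withdrawing acetoxy group and not adjacent to the quaternary C1; the minor 6-oxo isomer is removed by chromatography and no stereocentre is involved.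

Step 3
Reactants: 4 (1R,2S,4R)-5-oxobornan-2-endo-yl acetate; 5 p-toluenesulfonohydrazide
Product: 6 (1R,2S,4R)-5-(tosylhydrazono)bornan-2-endo-yl acetate
Conditions: TsNHNH2, AcOH (cat.), EtOH, 70 °C
Reagents that add atoms: p-toluenesulfonohydrazide, Cc1ccc(cc1)S(=O)(=O)NN
Why: Acid-catalysed condensation of the ketone with the sulfonyl hydrazide (tosylhydrazone formation) leaves the ester, the ring system and all stereocentres untouched.

Step 4
Reactants: 6 (1R,2S,4R)-5-(tosylhydrazono)bornan-2-endo-yl acetate
Product: 8 (1R,2S,4S)-born-5-en-2-endo-ol, via C5-vinyllithium lithium alkoxide 7 (not isolated)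
Conditions: MeLi (6 equiv), Et2O, 0 °C → rt; then H2O
Reagents that add atoms: none
Why: Shapiro reaction, in which MeLi removes N–H and then a C6 hydrogen (C4 is a bridgehead and cannot be deprotonated), loss of sulfinate and N2 leaves the C5 vinyllithium that water protonates to the C5=C6 alkene, while the same reagent cleaves the acetate by double addition; C1, C2 and C4 are not involved.

Step 5
Reactants: 9 5-fluororesorcinol; 10 N,N-dimethylformamide
Product: 12 2-fluoro-4,6-dihydroxybenzaldehyde, via aryl iminium chloride 11 (not isolated)
Conditions: POCl3, DMF, MeCN, −15 °C → rt; then H2O, 50 °C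
Reagents that add atoms: N,N-dimethylformamide, CN(C)C=O; water, O
Why: Vilsmeier–Haack formylation, in which the chloroiminium electrophile should attack the carbon para to one hydroxyl and ortho to the other (two equivalent sites) as resorcinols normally do, and not the doubly flanked carbon between the hydroxyls; formylating before protection avoids a directed lithiation of the bis-MOM ether, which would metalate between the two acetal oxygens and give the wrong 4-fluoro isomer.

Step 6
Reactants: 12 2-fluoro-4,6-dihydroxybenzaldehyde; 13 chloromethyl methyl ether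
Product: 14 2-fluoro-4,6-bis(methoxymethoxy)benzaldehyde
Conditions: NaH, MOMCl, DMF, 0 °C → rt
Reagents that add atoms: chloromethyl methyl ether, COCCl
Why: O-alkylation of both phenoxides by the α-chloro ether (Williamson-type acetal protection), with NaH needed to free the hydroxyl that is hydrogen-bonded to the formyl group.

Step 7
Reactants: 8 (1R,2S,4S)-born-5-en-2-endo-ol; 14 2-fluoro-4,6-bis(methoxymethoxy)benzaldehyde
Product: 16 2-{[(1R,2S,4S)-born-5-en-2-endo-yl]oxy}-4,6-bis(methoxymethoxy)benzaldehyde, via sodium born-5-en-2-endo-olate 15 (not isolated)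
Conditions: NaH, THF, 0 °C; then 14, THF–DMF, 0 °C → rt
Reagents that add atoms: none
Why: SNAr (addition–elimination), in which the sodium alkoxide, guided by coordination to the formyl oxygen, attacks the ortho C–F carbon and the formyl group stabilises the Meisenheimer anion, both OMOM groups being meta to fluorine; the C2–O bond of the alcohol is never broken, so the endo configuration is kept, and the temperature stays at or below rt so that the homoallylic alkoxide does not fragment by retro-[4+2] reaction.

Step 8
Reactants: 16 2-{[(1R,2S,4S)-born-5-en-2-endo-yl]oxy}-4,6-bis(methoxymethoxy)benzaldehyde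
Product: 17 oxepanone-bridged bornane aryl ketone, bis-MOM ether (bornane 1R,2S,4R,6R; C2-endo oxygen and C6-endo carbonyl carbon on adjacent ring carbons, OMOM ortho and para to the carbonyl)
Conditions: [Rh(cod)2]BF4 (10 mol %), dppe (10 mol %), H2 (1 atm) then Ar purge, ClCH2CH2Cl, 70 °C
Reagents that add atoms: none
Why: Oxidative addition of the formyl C–H bond to the cationic bisphosphine complex of monovalent rhodium gives an acyl hydride of trivalent rhodium held in a five-membered chelate by the aryl ether oxygen, which slows decarbonylation; the C5=C6 alkene, bound through its endo face, inserts into Rh–H with hydrogen going to C5 and rhodium to C6, and C–C reductive elimination releases the ketone. The closest known reaction type is the chelation-assisted rhodium-catalysed intramolecular hydroacylation of ortho-(alkenyloxy)- and ortho-(alkenylthio)benzaldehydes to seven-membered aryl ketones. The oxepanone ring closes in a formal 7-exo-trig mode (bond to the proximal alkene carbon C6, C5 staying outside the new ring) through an eight-membered acyl alkyl rhodacycle. The new C6 stereocentre is set by the substrate, because the tether hanging from the 2-endo oxygen can deliver the acyl group only to the endo lobe of C6, and the exo face is in any case screened by the syn methyl on C7. The step needs regioselectivity (C6 over C5, seven- over eight-membered ring), endo facial selectivity and hydroacylation in preference to decarbonylation; the first two follow from the 1,3-endo relationship of the C2 oxygen and C6 across C1, the third from oxygen chelation and the strain of the bridged alkene, which cannot isomerise because both allylic carbons are bridgeheads.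

Step 9
Reactants: 17 oxepanone-bridged bornane aryl ketone, bis-MOM ether
Product: 19 oxepane-bridged bornane bis-MOM ether (bornane 1R,2S,4R,6S; benzylic CH2 on C6-endo), via ketone hydrazone 18 (not isolated)
Conditions: N2H4·H2O, KOH, diethylene glycol, 130 °C then 200 °C
Reagents that add atoms: none
Why: Wolff–Kishner reduction in the Huang-Minlon form, where hydrazone formation and base-induced loss of N2 turn the aryl ketone into the benzylic CH2 under conditions to which MOM acetals and the alkyl aryl ether are inert; C6, although α to the carbonyl, keeps its configuration because only the endo epimer can span the seven-membered ring.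

Step 10
Reactants: 19 oxepane-bridged bornane bis-MOM ether; 20 N-methoxy-N,3-dimethylbutanamide
Product: 23 bis-MOM aryl isobutyl ketone (19 carrying a 3-methylbutanoyl group on the ring carbon between the two OMOM groups), via aryllithium 21 (not isolated), via lithium hemiaminal adduct 22 (not isolated)
Conditions: n-BuLi, THF, 0 °C; then 20, −78 °C → rt; then H2O
Reagents that add atoms: N-methoxy-N,3-dimethylbutanamide, CC(C)CC(=O)N(C)OC
Why: Directed ortho-metalation followed by Weinreb ketone synthesis, in which n-BuLi removes the ring hydrogen flanked by two chelating OMOM groups in preference to the one between OMOM and the hindered bornyl ether, and the aryllithium adds only once because the chelated tetrahedral adduct survives until work-up.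

Step 11
Reactants: 23 bis-MOM aryl isobutyl ketone
Product: 24 des-formyl diphenol ketone (23 with both MOM groups replaced by H)
Conditions: HCl (3 M aq), MeOH, 50 °C
Reagents that add atoms: none
Why: Acid-catalysed cleavage of the MOM acetals by transacetalisation to methanol (acetal hydrolysis), which the secondary alkyl aryl ether and the ketone tolerate, with no stereocentre touched.

Step 12
Reactants: 24 des-formyl diphenol ketone; 25 dichloromethyl methyl ether
Product: 27 CNP0246493.1 (24 carrying CHO on the last free ring carbon, between a hydroxyl and the ether oxygen), via aryl chloro(methoxy)methane 26 (not isolated)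
Conditions: Cl2CHOMe, TiCl4, CH2Cl2, −78 → 0 °C; then ice-cold aq HCl
Reagents that add atoms: dichloromethyl methyl ether, COC(Cl)Cl; water, O
Why: Rieche formylation, in which TiCl4 ionises Cl2CHOMe to a chloro(methoxy)carbenium electrophile that substitutes the only unsubstituted ring carbon, ortho to a titanium-bound phenoxide, and hydrolysis of the chloro ether on work-up releases the aldehyde while the acyl group and the stereocentres are spectators.

**Compound list**

1 | (1R,2S,4R)-(+)-borneol (endo-1,7,7-trimethylbicyclo[2.2.1]heptan-2-ol) | CC1(C)[C@@H]2CC[C@@]1(C)[C@@H](O)C2 | starting material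
2 | acetic anhydride | CC(=O)OC(C)=O | starting material
3 | (1R,2S,4R)-bornyl acetate | CC1(C)[C@@H]2CC[C@@]1(C)[C@@H](OC(C)=O)C2 | intermediate
4 | (1R,2S,4R)-5-oxobornan-2-endo-yl acetate | CC1(C)[C@@H]2C(=O)C[C@@]1(C)[C@@H](OC(C)=O)C2 | intermediate
5 | p-toluenesulfonohydrazide | Cc1ccc(cc1)S(=O)(=O)NN | starting material
6 | (1R,2S,4R)-5-(tosylhydrazono)bornan-2-endo-yl acetate | CC1(C)[C@@H]2C(=NNS(=O)(=O)c3ccc(C)cc3)C[C@@]1(C)[C@@H](OC(C)=O)C2 | intermediate
7 | lithium 5-lithioborn-5-en-2-endo-olate (formed in the flask) | CC1(C)[C@@H]2C([Li])=C[C@@]1(C)[C@@H](O[Li])C2 | intermediate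
8 | (1R,2S,4S)-born-5-en-2-endo-ol (1,7,7-trimethylbicyclo[2.2.1]hept-5-en-2-ol) | CC1(C)[C@@H]2C=C[C@@]1(C)[C@@H](O)C2 | intermediate
9 | 5-fluororesorcinol | Oc1cc(O)cc(F)c1 | starting material
10 | N,N-dimethylformamide | CN(C)C=O | starting material
11 | N-(2-fluoro-4,6-dihydroxybenzylidene)-N-methylmethanaminium chloride (formed in the flask) | C[N+](C)=Cc1c(F)cc(O)cc1O.[Cl-] | intermediate
12 | 2-fluoro-4,6-dihydroxybenzaldehyde | O=Cc1c(F)cc(O)cc1O | intermediate
13 | chloromethyl methyl ether | COCCl | starting material
14 | 2-fluoro-4,6-bis(methoxymethoxy)benzaldehyde | O=Cc1c(F)cc(OCOC)cc1OCOC | intermediate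
15 | sodium (1R,2S,4S)-born-5-en-2-endo-olate (formed in the flask) | CC1(C)[C@@H]2C=C[C@@]1(C)[C@@H]([O-])C2.[Na+] | intermediate
16 | 2-{[(1R,2S,4S)-born-5-en-2-endo-yl]oxy}-4,6-bis(methoxymethoxy)benzaldehyde | C1=C[C@@H]3C[C@H](Oc2cc(OCOC)cc(OCOC)c2C=O)[C@@]1(C)C3(C)C | intermediate
17 | oxepanone-bridged bornane aryl ketone, bis-MOM ether (bornane 1R,2S,4R,6R; C2-endo–O–arene–C(=O)–C6-endo, OMOM ortho and para to C=O) | COCOc1cc(OCOC)cc2c1C(=O)[C@@H]1C[C@@H]3C[C@H](O2)[C@@]1(C)C3(C)C | intermediate
18 | hydrazone of ketone 17 (formed in the flask) | COCOc1cc(OCOC)cc2c1C(=NN)[C@@H]1C[C@@H]3C[C@H](O2)[C@@]1(C)C3(C)C | intermediate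
19 | oxepane-bridged bornane bis-MOM ether (bornane 1R,2S,4R,6S; benzylic CH2 on C6-endo) | COCOc1cc(OCOC)cc2c1C[C@@H]1C[C@@H]3C[C@H](O2)[C@@]1(C)C3(C)C | intermediate
20 | N-methoxy-N,3-dimethylbutanamide | CC(C)CC(=O)N(C)OC | starting material
21 | aryllithium of 19, lithiated between the two OMOM groups (formed in the flask) | COCOc1c([Li])c(OCOC)cc2c1C[C@@H]1C[C@@H]3C[C@H](O2)[C@@]1(C)C3(C)C | intermediate
22 | lithium hemiaminal adduct of 21 and 20 (formed in the flask; new carbon configuration undefined) | COCOc1c(C(O[Li])(CC(C)C)N(C)OC)c(OCOC)cc2c1C[C@@H]1C[C@@H]3C[C@H](O2)[C@@]1(C)C3(C)C | intermediate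
23 | bis-MOM aryl isobutyl ketone (3-methylbutanoyl between the two OMOM groups) | COCOc1c(C(=O)CC(C)C)c(OCOC)cc2c1C[C@@H]1C[C@@H]3C[C@H](O2)[C@@]1(C)C3(C)C | intermediate
24 | des-formyl diphenol ketone | CC(C)CC(=O)c1c(O)cc2c(c1O)C[C@@H]1C[C@@H]3C[C@H](O2)[C@@]1(C)C3(C)C | intermediate
25 | dichloromethyl methyl ether | COC(Cl)Cl | starting material
26 | aryl chloro(methoxy)methane from 24 (formed in the flask; new carbon configuration undefined) | CC(C)CC(=O)c1c(O)c(C(Cl)OC)c2c(c1O)C[C@@H]1C[C@@H]3C[C@H](O2)[C@@]1(C)C3(C)C | intermediate
27 | CNP0246493.1 | CC(C)CC(=O)c1c(O)c(C=O)c2c(c1O)C[C@@H]1C[C@@H]3C[C@H](O2)[C@@]1(C)C3(C)C | target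

**Step count and risks**

Total step count: 12. Longest linear sequence: 10 steps (steps 1–4 and 7–12, from 1); the arene branch (steps 5–6) joins at step 7.

Steps most likely to fail:

1. Step 8. The acyl rhodium hydride may lose CO faster than the alkene inserts, because the hindered, neutral ether oxygen may chelate too weakly or the metal may not reach the concave endo face; the catalyst would then die as a carbonyl complex. The fallback sets out from 16 and forms the same C–C bond by a radical chain. Oxidation of 16 (NaClO2, NaH2PO4, 2-methylbut-2-ene, t-BuOH–H2O) should give 2-(born-5-en-2-endo-yloxy)-4,6-bis(methoxymethoxy)benzoic acid F1. PhSeSePh and n-Bu3P should convert this into the corresponding Se-phenyl selenoester F2. Slow addition of n-Bu3SnH and AIBN (benzene, 80 °C) would generate the aroyl radical, which should add to the endo lobe of C6 in 7-exo fashion; the C5 radical then takes hydrogen from the stannane. The fallback comes back to the route at 17.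

2. Step 7. Substitution by a hindered secondary alkoxide at an electron-rich ring may be slow, so that hydride transfer from the alkoxide to the aldehyde, addition to the formyl group or, on warming, retro-[4+2] fragmentation of the homoallylic alkoxide could compete. The fallback sets out from 14 and replaces the formyl activator by a nitrile, which cannot accept hydride and allows substitution at low temperature. I2 and aqueous NH3 in THF should give 2-fluoro-4,6-bis(methoxymethoxy)benzonitrile F3. The sodium alkoxide of 8 (NaH, THF, 0 °C → rt) should displace fluoride to give 2-(born-5-en-2-endo-yloxy)-4,6-bis(methoxymethoxy)benzonitrile F4. Half-reduction with i-Bu2AlH (toluene, −78 °C) and mild aqueous hydrolysis of the imine returns the route to 16.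

3. Step 9. Hydrazone formation may stall at the hindered, electron-rich aryl ketone, and forcing conditions could cause base-mediated degradation. The fallback sets out from 17 and removes the oxygen by a radical deoxygenation. LiAlH4 (THF, 0 °C) should give the benzylic alcohol F5. NaH, CS2 and MeI should convert it into the O-benzylic S-methyl xanthate F6. n-Bu3SnH and AIBN (toluene, 110 °C, Barton–McCombie deoxygenation) should then cleave the C–O bond through the stabilised benzylic radical. The fallback comes back to the route at 19.

**Further compounds**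

F1 | step 8 | 2-{[(1R,2S,4S)-born-5-en-2-endo-yl]oxy}-4,6-bis(methoxymethoxy)benzoic acid | C1=C[C@@H]3C[C@H](Oc2cc(OCOC)cc(OCOC)c2C(=O)O)[C@@]1(C)C3(C)C
F2 | step 8 | Se-phenyl 2-{[(1R,2S,4S)-born-5-en-2-endo-yl]oxy}-4,6-bis(methoxymethoxy)benzenecarboselenoate | C1=C[C@@H]3C[C@H](Oc2cc(OCOC)cc(OCOC)c2C(=O)[Se]c4ccccc4)[C@@]1(C)C3(C)C
F3 | step 7 | 2-fluoro-4,6-bis(methoxymethoxy)benzonitrile | N#Cc1c(F)cc(OCOC)cc1OCOC
F4 | step 7 | 2-{[(1R,2S,4S)-born-5-en-2-endo-yl]oxy}-4,6-bis(methoxymethoxy)benzonitrile | C1=C[C@@H]3C[C@H](Oc2cc(OCOC)cc(OCOC)c2C#N)[C@@]1(C)C3(C)C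
F5 | step 9 | benzylic alcohol from ketone 17 (carbinol configuration undefined) | COCOc1cc(OCOC)cc2c1C(O)[C@@H]1C[C@@H]3C[C@H](O2)[C@@]1(C)C3(C)C
F6 | step 9 | O-benzylic S-methyl xanthate of F5 | COCOc1cc(OCOC)cc2c1C(OC(=S)SC)[C@@H]1C[C@@H]3C[C@H](O2)[C@@]1(C)C3(C)C
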